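The readings were generated by integration for an exercise; the scatter is artificial.

3 questions stand on this flask, and I answer them by reckoning, taking the amount of X as 100 percent minus a few small corrections and computing those corrections.

| setting | Saturday's | Friday's | Thursday's | flask |
|---|---|---|---|---|
| Z | 0.020 M | 0.020 M | 0.010 M | 0.020 M |
| Q | 0.056 M | 0.088 M | 0.040 M | 0.0400 M |
| remark | run made earlier | run made earlier | run made earlier |  |
| time |  |  |  | 25 min |

- Saturday's (time / min: X / %): 2.50: 81.0; 8.00: 98.2; 15.0: 99.6; 20.0: 98.9; 30.0: 98.4
- Friday's (time / min: X / %): 6.00: 98.8; 12.0: 98.7; 20.0: 98.4; 25.0: 98.0; 30.0: 97.7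
- Thursday's (time / min: X / %): 2.50: 72.3; 8.00: 97.3; 15.0: 98.1; 20.0: 97.6; 30.0: 97.4

(standard deviation of a reading: 0.5 percentage points)

- a reading or a percentage of X counts all its forms, free or not

- equivalents of Q to Z, everything else as given, that leave most X at 25 min
- the amount of X then, in percent of the Z charged
- the amount of X with the amounts as given

First I take the main step by itself, Z + Q → X, with Z as the limiting reagent. One Q goes with each Z, so cQ − cZ stays constant and ln(cQ/cZ) climbs in a straight line with slope k(cQ − cZ). Saturday's first reading gives 0.244 M⁻¹ s⁻¹ for k, the pairing constant, and Thursday's first reading, from another charge, gives 0.241 M⁻¹ s⁻¹. With Saturday's value I reckon that the flask keeps 0.0328% of its Z at 25 min.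

Then I add the slow fall. Friday's readings of X drop by 1.1 percentage points in 24.0 min, and I suppose this is a further addition of Q to X, so I scale it by the excess of Q, which gives my estimate for the flask, a fall of 0.34 points by 25 min. Last comes the rest: Friday's line, run back to the start, leaves a gap of 0.92 points as a reading, and the flask has Friday's cZ, so I keep that gap. My n is therefore 98.7%.

Less Q raises the Z correction and lowers the fall, and the two slopes balance at an excess of 0.0191 M, which is 1.95 equivalents, with X at 98.7%.

The forecast, which holds the fall “nearly independent of Q”, gives 98.4% for n, lower than my figure, and 98.5% at 1.9 equiv.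

The flask gives 99.1% for n, and with the charge of Q moved, the most X at 25 min is 99.1%, at 1.97 equiv.

    Q + X → J (k = 0.00710 M⁻¹ s⁻¹)
    Z + Q → X (k = 0.250 M⁻¹ s⁻¹)
    X ⇌ L (K = 0.530, k = 0.00750 s⁻¹)
    D ⇌ X, rate k4*(cs4 - [X]) while solid is left; crystals form when [X] > cs4 (solubility = 0.230 mM, k = 1.30 s⁻¹)

At 25.0 min the flask holds 0.0280% of its Z, beside the 0.0328% that k gave. With Q lowered and the rest held, n has moved by 5 points at 0.0235 M. The neighbour charged with 0.016 M of Q lies below that, and there Q is the smaller charge, so the same k, turned round, leaves 5.66% of its Q at 25 min, and that neighbour flask holds 5.4% of its Q, with X at 75.0%.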